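**Remark on the chemistry:** the target, 7-hydroxy-5,6,8,3',4'-pentamethoxyflavone, is planar and has no stereocentre, so the achiral compound itself is the "single enantiomer given". The racemic intermediates 5, 6, 7 and 10 lose their stereocentre on the way.

Flavone numbering is used for the target: ring A = C4a, C5, C6, C7, C8, C8a; pyranone = O1, C2, C3, C4; ring B = C1'–C6'.

## The problem

The target is a 2-aryl-4H-chromen-4-one whose ring B (3,4-dimethoxyphenyl) and pyranone ring are routine. The difficulty lies in ring A, which is hexasubstituted: C4a carries the carbonyl carbon C4, C8a carries the ring oxygen O1, and C5, C6, C7 and C8 each carry one more oxygen. Of these five A-ring oxygens exactly one, O7, must be a free phenol, flanked by the methoxy groups on C6 and C8; O5, O6 and O8 are methyl ethers and O1 is part of the pyranone.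

Differentiation by inherent reactivity runs the wrong way. Lewis acids remove the C5 methyl through peri-chelation to C4=O, and alkylation of a polyhydroxyflavone hits O7 first and the chelated O5 last. The classical assembly uses C4a as a Friedel–Crafts nucleophile on a pentaoxygenated benzene, and that arene, with its oxygens already told apart, is itself a multistep target. The electron-rich rings are prone to over-oxidation and the 5-OMe is labile to Lewis acids, so the late steps must be mild.

The feature that opens another way is this: C7 (bearing OH) is para to C4a, the only A-ring carbon with a carbon substituent, and the four carbons between them (C5, C6, C8, C8a) all bear oxygen. Ring A therefore has a local mirror plane through C7 and C4a. It is the reductively aromatized 1,2-adduct of tetramethoxy-1,4-benzoquinone, whose two carbonyl carbons are C7 and C4a.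

## Retrosynthesis

**11 ⇒ 9 (O1–C2 bond and the C2=C3 unsaturation).** The pyranone is opened at O1–C2 to the 2'-hydroxychalcone 9, with flavanone 10 as the intermediate oxidation level. Closure at O1–C2 uses an oxygen already on ring A. The neighbouring cut at C4a–C4 would again need a nucleophilic C4a on a pre-built pentaoxygenated aryl ether. Precursor 9 is acyclic between the rings. The forward reaction must close the ring through the ortho hydroxyl (the para hydroxyl cannot reach) and dehydrogenate C2–C3 without touching the electron-rich rings.

**9 ⇒ 8 (one O–CH3 bond).** The ortho hydroxyl of 9 is traced back to a methoxy group. In 8 the two methoxy groups ortho to the carbonyl-bearing carbon are related by the local mirror plane, so either one may be cleaved and no regiochemical question arises. The forward reaction must remove exactly one of them, which the carbonyl can direct by chelation.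

**8 ⇒ 7 (C4=O and C2=C3 ⇒ alkyne plus carbinol).** The enone is the Meyer–Schuster product of propargylic alcohol 7. This transform changes C4 from a carbonyl carbon into an sp carbon, the only form in which C4 can act as a nucleophile, and so prepares the inverted-polarity cut that follows. The forward reaction asks for a formal 1,3-shift of hydroxyl, helped by the cation-stabilizing veratryl group on the carbinol carbon.

**7 ⇒ 2 + 5 (C4a–C4 bond, key disconnection).** The aryl–alkynyl bond is cut with reversed polarity: C4a is the electrophile, as a carbonyl carbon of quinone 2, and C4 the nucleophile, as the acetylide of 5. A cross-coupling at the same bond would need a pentaoxygenated aryl halide with O7 already distinguished. Here the distinction is created by the reaction: addition gives quinol 6, and its reductive aromatization turns the untouched carbonyl into the phenol para to the new bond. The precursor 2 is a symmetric C10 quinone with four identical methoxy groups. The forward reaction must add once, at carbonyl carbon, and then lose the tertiary hydroxyl reductively.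

**5 ⇒ 3 + 4 and 2 ⇒ 1.** Alcohol 5 is the ethynyl adduct of aldehyde 3 with Grignard reagent 4. Quinone 2 arises from chloranil 1 by fourfold substitution of chloride by methoxide.

## Roads not taken

**Alternative 1:** (the most obvious) Cut O1–C2 and C2–C3 in the Baker–Venkataraman sense. Ring A arrives as 1-[4-(benzyloxy)-2-hydroxy-3,5,6-trimethoxyphenyl]ethanone A1; O-aroylation and base-induced acyl shift give the 1,3-diketone A2, followed by acid cyclization and hydrogenolysis. The ring-forming chemistry is reliable, but A1 needs its five oxygens installed and told apart one by one on a benzene nucleus (benzyl on the future O7, one free hydroxyl, three methyl ethers). That is a long linear run-up with protecting groups before any flavone bond is made. In the chosen plan the same differentiation follows from the constitution of quinone 2, without a protecting group.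

**Alternative 2:** Cut the C6–O and C8–O bonds and oxygenate a simpler flavone late. 5,7-Dihydroxy-3',4'-dimethoxyflavone A3 would be dibrominated at C6 and C8 to A4 and converted by copper-mediated twofold methoxylation into the 5,7-dihydroxy-6,8-dimethoxyflavone A5. The forward key step places both missing oxygens at once, but it ends with O5 and O7 both free. The target then needs O5 methylated and O7 free, against the inherent order (O7 reacts first, the chelated O5 last). That costs protection of O7, a forced methylation of O5 and deprotection. In addition, methoxylation of a dibromo polyphenol competes with loss of bromine.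

**Alternative 3:** Cut C4a–C5 and C8–C8a and build ring A by a squarate (cyclobutenone) ring expansion. Addition of a 3-metalated 6-aryl-4-pyranone to a squaric diester would give the 4-hydroxy-4-pyranonyl-cyclobutenone A6. Thermal 4π ring opening and 6π closure onto the pyranone double bond would then give the 5,8-dihydroxy-6,7-dimethoxyflavone A7. This is also a de novo A ring, but the two carbonyl-derived oxygens land on C5 and C8 and the two ester oxygens on C6 and C7. O7 is then not distinguished from O6, and O5/O8 still need methylation. A mixed squarate with a regioselective addition would be required. In the chosen plan the carbonyl-derived free hydroxyl is O7 itself.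

Key step: step 3

## Route

**Step 1**
Reactants: 1 chloranil (2,3,5,6-tetrachlorocyclohexa-2,5-diene-1,4-dione)
Product: 2 2,3,5,6-tetramethoxycyclohexa-2,5-diene-1,4-dione (tetramethoxy-1,4-benzoquinone)
Conditions: NaOMe (excess), MeOH, reflux
Reagents that add atoms: sodium methoxide, [Na+].[O-]C
Why: Each chlorine sits on a carbon β to a quinone carbonyl, so methoxide should replace all four by addition–elimination (vinylogous acyl substitution); heating with excess methoxide is meant to carry the slower third and fourth substitutions to completion.

**Step 2**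
Reactants: 3 3,4-dimethoxybenzaldehyde; 4 ethynylmagnesium bromide
Product: 5 1-(3,4-dimethoxyphenyl)prop-2-yn-1-ol (racemic)
Conditions: THF, 0 °C to rt; then sat. aq. NH4Cl
Reagents that add atoms: none
Why: Grignard addition of an acetylide to an aryl aldehyde; the carbinol centre is formed racemic, which is immaterial because it becomes sp2 in step 4.

**Step 3**
Reactants: 5 1-(3,4-dimethoxyphenyl)prop-2-yn-1-ol; 2 tetramethoxy-1,4-benzoquinone
Product: 7 4-[3-(3,4-dimethoxyphenyl)-3-hydroxyprop-1-yn-1-yl]-2,3,5,6-tetramethoxyphenol (racemic), via alkynyl para-quinol 6 (not isolated)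
Conditions: 5, n-BuLi (2.2 equiv), THF, −78 to −20 °C; then 2, THF, −78 °C; then AcOH, Zn dust, 0 °C to rt
Reagents that add atoms: none
Why: Double deprotonation of 5 gives the alkoxide–acetylide, whose sp carbon adds 1,2 to one carbonyl of 2 (1,2-addition of a lithium acetylide to a p-quinone, a known reaction type); all four ring carbons next to the carbonyls are fully substituted and donor-bearing, so the carbonyl carbon is the only open electrophilic site, and lithium chelation by the flanking methoxy groups should assist. Because 2 is fully symmetric, both carbonyls and all four methoxy groups are equivalent and no regiochemical choice exists. Mono-addition is needed and the substrate secures it: after the first addition the remaining carbonyl is a doubly vinylogous ester in an anionic adduct and is far less electrophilic. Acetic acid then liberates quinol 6, and zinc transfers two electrons to the cross-conjugated dienone; the resulting dienolate expels the tertiary propargylic hydroxyl and the ring aromatizes (reductive aromatization of a p-quinol to a phenol, also a known reaction type). The carbonyl that was not attacked thereby becomes the free phenol para to the new C–C bond, the future 7-OH, while the four methoxy groups become the substituents at the future C5, C6, C8 and C8a. No ring is closed and no stereocentre is set: the quaternary carbon of 6 carries two identical ring arms, and the carbinol centre inherited from 5 is racemic and is destroyed in step 4. The selectivity that must hold is carbonyl addition over electron transfer or displacement of methoxide, which the low temperature, the hard acetylide and the electron-rich, weakly oxidizing quinone all favour.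

**Step 4**
Reactants: 7 4-[3-(3,4-dimethoxyphenyl)-3-hydroxyprop-1-yn-1-yl]-2,3,5,6-tetramethoxyphenol
Product: 8 (E)-3-(3,4-dimethoxyphenyl)-1-(4-hydroxy-2,3,5,6-tetramethoxyphenyl)prop-2-en-1-one
Conditions: TsOH·H2O (10 mol%), MeCN–H2O, 60 °C
Reagents that add atoms: none
Why: Meyer–Schuster rearrangement: the veratryl group stabilizes the propargylic cation, water returns at the alkyne carbon bonded to ring A, and the allenol tautomerizes to the E-enone, so the former acetylide carbon becomes C4=O and the carbinol carbon becomes the future C2; direct hydration of the electron-rich aryl alkyne followed by dehydration would converge on the same enone.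

**Step 5**
Reactants: 8 (E)-3-(3,4-dimethoxyphenyl)-1-(4-hydroxy-2,3,5,6-tetramethoxyphenyl)prop-2-en-1-one
Product: 9 (E)-1-(2,4-dihydroxy-3,5,6-trimethoxyphenyl)-3-(3,4-dimethoxyphenyl)prop-2-en-1-one
Conditions: BCl3 (2.2 equiv), CH2Cl2, −78 to 0 °C; then aq. HCl
Reagents that add atoms: none
Why: Chelation-controlled ether cleavage: boron bound to the ketone oxygen delivers chloride to the methyl of an ortho methoxy group through a six-membered chelate; the two ortho methoxy groups are equivalent by the local symmetry of ring A, and once one is cleaved the carbonyl is tied up in the boron chelate, which should spare the second; one equivalent of BCl3 is consumed by the free phenol.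

**Step 6**
Reactants: 9 (E)-1-(2,4-dihydroxy-3,5,6-trimethoxyphenyl)-3-(3,4-dimethoxyphenyl)prop-2-en-1-one
Product: 11 2-(3,4-dimethoxyphenyl)-7-hydroxy-5,6,8-trimethoxy-4H-chromen-4-one (target), via flavanone 10 (not isolated)
Conditions: I2 (10 mol%), DMSO, 120 °C
Reagents that add atoms: none
Why: Iodine/DMSO oxidative cyclization of a 2'-hydroxychalcone: 6-endo oxa-Michael addition of the ortho hydroxyl gives flavanone 10 (C2 racemic, then erased), α-iodination at C3 and loss of HI give the flavone, and DMSO reoxidizes HI to iodine; only the ortho hydroxyl can reach the β-carbon, so the para hydroxyl remains as the free 7-OH and ring A has no free position for iodination.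

## Compound list

1 | chloranil (2,3,5,6-tetrachlorocyclohexa-2,5-diene-1,4-dione) | O=C1C(Cl)=C(Cl)C(=O)C(Cl)=C1Cl | starting material
2 | 2,3,5,6-tetramethoxycyclohexa-2,5-diene-1,4-dione | COC1=C(OC)C(=O)C(OC)=C(OC)C1=O | intermediate
3 | 3,4-dimethoxybenzaldehyde | COc1ccc(C=O)cc1OC | starting material
4 | ethynylmagnesium bromide | C#C[Mg]Br | starting material
5 | 1-(3,4-dimethoxyphenyl)prop-2-yn-1-ol (racemic) | COc1ccc(C(O)C#C)cc1OC | intermediate
6 | 4-[3-(3,4-dimethoxyphenyl)-3-hydroxyprop-1-yn-1-yl]-4-hydroxy-2,3,5,6-tetramethoxycyclohexa-2,5-dien-1-one (racemic) | COc1ccc(C(O)C#CC2(O)C(OC)=C(OC)C(=O)C(OC)=C2OC)cc1OC | intermediate (not isolated)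
7 | 4-[3-(3,4-dimethoxyphenyl)-3-hydroxyprop-1-yn-1-yl]-2,3,5,6-tetramethoxyphenol (racemic) | COc1ccc(C(O)C#Cc2c(OC)c(OC)c(O)c(OC)c2OC)cc1OC | intermediate
8 | (E)-3-(3,4-dimethoxyphenyl)-1-(4-hydroxy-2,3,5,6-tetramethoxyphenyl)prop-2-en-1-one | COc1ccc(/C=C/C(=O)c2c(OC)c(OC)c(O)c(OC)c2OC)cc1OC | intermediate
9 | (E)-1-(2,4-dihydroxy-3,5,6-trimethoxyphenyl)-3-(3,4-dimethoxyphenyl)prop-2-en-1-one | COc1ccc(/C=C/C(=O)c2c(O)c(OC)c(O)c(OC)c2OC)cc1OC | intermediate
10 | 2-(3,4-dimethoxyphenyl)-7-hydroxy-5,6,8-trimethoxy-2,3-dihydro-4H-chromen-4-one (racemic) | COc1ccc(C2CC(=O)c3c(OC)c(OC)c(O)c(OC)c3O2)cc1OC | intermediate (not isolated)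
11 | 2-(3,4-dimethoxyphenyl)-7-hydroxy-5,6,8-trimethoxy-4H-chromen-4-one | COc1ccc(-c2cc(=O)c3c(OC)c(OC)c(O)c(OC)c3o2)cc1OC | target

## Step count and risks

Total steps: 6. Longest linear sequence: 5 (steps 2, 3, 4, 5, 6 from aldehyde 3; the branch from chloranil 1 is equally long).

**Step 3 (key step).** The organolithium may reduce the quinone by electron transfer, or attack a methoxy-bearing ring carbon with loss of methoxide instead of adding to the carbonyl. In the second stage the reductive loss of the tertiary hydroxyl may be incomplete, or the acid may ionize the veratryl carbinol too early. The fallback makes the same C4a–C4 bond with normal polarity by cross-coupling. It sets out from quinone 2, which is reduced with sodium dithionite to 2,3,5,6-tetramethoxybenzene-1,4-diol F1. One hydroxyl is converted with triflic anhydride (1 equiv) and pyridine into 4-hydroxy-2,3,5,6-tetramethoxyphenyl trifluoromethanesulfonate F2; the symmetric diol should give mono- and bis-triflate, to be separated. Sonogashira coupling of F2 with alkyne 5 (Pd catalyst, CuI, Et3N, DMF, heat) comes back to the route at 7.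

**Step 4.** The veratryl-stabilized propargylic cation may be captured by an arene or a phenol oxygen of a second molecule instead of by water, leading to oligomers, or an ortho methoxy group may close onto the activated alkyne. The fallback reaches the flavone through the 1,3-diketone oxidation level instead of the chalcone. It sets out from 7 and proceeds as follows:
- Oxidation of the carbinol with MnO2 gives 1-(3,4-dimethoxyphenyl)-3-(4-hydroxy-2,3,5,6-tetramethoxyphenyl)prop-2-yn-1-one F3.
- Conjugate addition of pyrrolidine gives the enaminone (E)-1-(3,4-dimethoxyphenyl)-3-(4-hydroxy-2,3,5,6-tetramethoxyphenyl)-3-(pyrrolidin-1-yl)prop-2-en-1-one F4.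
- Aqueous acid hydrolysis gives 1-(3,4-dimethoxyphenyl)-3-(4-hydroxy-2,3,5,6-tetramethoxyphenyl)propane-1,3-dione F5.
- Chelation-controlled mono-demethylation with BCl3 gives 1-(2,4-dihydroxy-3,5,6-trimethoxyphenyl)-3-(3,4-dimethoxyphenyl)propane-1,3-dione F6.
- Acid-catalysed cyclodehydration (cat. H2SO4, AcOH) comes back to the route at 11, bypassing 8, 9 and 10.

**Step 5.** A second methyl may be lost, from the other ortho methoxy group or from one next to the boron-bound phenol oxygen, or the Lewis acid and the HCl formed may add to or cyclize the enone. The fallback moves the demethylation to a ketone that has no enone. It sets out from quinone 2 and aldehyde 3: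
- 1-Ethoxyvinyllithium (from ethyl vinyl ether and t-BuLi) adds to 2 to give 4-(1-ethoxyvinyl)-4-hydroxy-2,3,5,6-tetramethoxycyclohexa-2,5-dien-1-one F7.
- Zn/AcOH reduces this to 4-(1-ethoxyvinyl)-2,3,5,6-tetramethoxyphenol F8.
- Dilute acid hydrolyses the enol ether to 1-(4-hydroxy-2,3,5,6-tetramethoxyphenyl)ethan-1-one F9.
- BCl3 removes one ortho methyl to give 1-(2,4-dihydroxy-3,5,6-trimethoxyphenyl)ethan-1-one F10.
- Claisen–Schmidt condensation of F10 with 3 (KOH, EtOH) comes back to the route at 9.

## Further compounds

F1 | step 3 | 2,3,5,6-tetramethoxybenzene-1,4-diol | COc1c(O)c(OC)c(OC)c(O)c1OC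
F2 | step 3 | 4-hydroxy-2,3,5,6-tetramethoxyphenyl trifluoromethanesulfonate | COc1c(O)c(OC)c(OC)c(OS(=O)(=O)C(F)(F)F)c1OC
F3 | step 4 | 1-(3,4-dimethoxyphenyl)-3-(4-hydroxy-2,3,5,6-tetramethoxyphenyl)prop-2-yn-1-one | COc1ccc(C(=O)C#Cc2c(OC)c(OC)c(O)c(OC)c2OC)cc1OC
F4 | step 4 | (E)-1-(3,4-dimethoxyphenyl)-3-(4-hydroxy-2,3,5,6-tetramethoxyphenyl)-3-(pyrrolidin-1-yl)prop-2-en-1-one | COc1ccc(C(=O)/C=C(/N2CCCC2)c2c(OC)c(OC)c(O)c(OC)c2OC)cc1OC
F5 | step 4 | 1-(3,4-dimethoxyphenyl)-3-(4-hydroxy-2,3,5,6-tetramethoxyphenyl)propane-1,3-dione | COc1ccc(C(=O)CC(=O)c2c(OC)c(OC)c(O)c(OC)c2OC)cc1OC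
F6 | step 4 | 1-(2,4-dihydroxy-3,5,6-trimethoxyphenyl)-3-(3,4-dimethoxyphenyl)propane-1,3-dione | COc1ccc(C(=O)CC(=O)c2c(O)c(OC)c(O)c(OC)c2OC)cc1OC
F7 | step 5 | 4-(1-ethoxyvinyl)-4-hydroxy-2,3,5,6-tetramethoxycyclohexa-2,5-dien-1-one | CCOC(=C)C1(O)C(OC)=C(OC)C(=O)C(OC)=C1OC
F8 | step 5 | 4-(1-ethoxyvinyl)-2,3,5,6-tetramethoxyphenol | CCOC(=C)c1c(OC)c(OC)c(O)c(OC)c1OC
F9 | step 5 | 1-(4-hydroxy-2,3,5,6-tetramethoxyphenyl)ethan-1-one | CC(=O)c1c(OC)c(OC)c(O)c(OC)c1OC
F10 | step 5 | 1-(2,4-dihydroxy-3,5,6-trimethoxyphenyl)ethan-1-one | CC(=O)c1c(O)c(OC)c(O)c(OC)c1OC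
A1 | alternative 1 | 1-[4-(benzyloxy)-2-hydroxy-3,5,6-trimethoxyphenyl]ethan-1-one | CC(=O)c1c(O)c(OC)c(OCc2ccccc2)c(OC)c1OC
A2 | alternative 1 | 1-[4-(benzyloxy)-2-hydroxy-3,5,6-trimethoxyphenyl]-3-(3,4-dimethoxyphenyl)propane-1,3-dione | COc1ccc(C(=O)CC(=O)c2c(O)c(OC)c(OCc3ccccc3)c(OC)c2OC)cc1OC
A3 | alternative 2 | 2-(3,4-dimethoxyphenyl)-5,7-dihydroxy-4H-chromen-4-one | COc1ccc(-c2cc(=O)c3c(O)cc(O)cc3o2)cc1OC
A4 | alternative 2 | 6,8-dibromo-2-(3,4-dimethoxyphenyl)-5,7-dihydroxy-4H-chromen-4-one | COc1ccc(-c2cc(=O)c3c(O)c(Br)c(O)c(Br)c3o2)cc1OC
A5 | alternative 2 | 2-(3,4-dimethoxyphenyl)-5,7-dihydroxy-6,8-dimethoxy-4H-chromen-4-one | COc1ccc(-c2cc(=O)c3c(O)c(OC)c(O)c(OC)c3o2)cc1OC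
A6 | alternative 3 | 4-[6-(3,4-dimethoxyphenyl)-4-oxo-4H-pyran-3-yl]-4-hydroxy-2,3-dimethoxycyclobut-2-en-1-one (racemic) | COC1=C(OC)C(O)(c2coc(-c3ccc(OC)c(OC)c3)cc2=O)C1=O
A7 | alternative 3 | 2-(3,4-dimethoxyphenyl)-5,8-dihydroxy-6,7-dimethoxy-4H-chromen-4-one | COc1ccc(-c2cc(=O)c3c(O)c(OC)c(OC)c(O)c3o2)cc1OC
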